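## Retrosynthetic overview

1. Numbering: C1 lactone C=O, C2 CH2, C3 CH–OO, C4 C(CH3)–O(lactone), C5 ring CH2, C6 C(CH3)–OO, C7–C16 side chain. The diene is made last by Horner–Wadsworth–Emmons olefination (C13=C14); C8–C13 come from cross-metathesis and diimide reduction of a C6-allyl group.
2. C6 is set by allylsilane addition to the C6 peroxycarbenium ion of a methoxy peroxyketal, with axial attack cis to the lactone oxygen.
3. The 1,2-dioxane (second and last ring) comes from H2O2/MeOH peroxyketalisation of a C6 methyl ketone, then 6-exo oxa-Michael closure of O–C3 onto a C2=C3 butenolide, directed by C4.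
4. The butenolide methyl ketone comes from β-fragmentation of a cyclobutanol, which cleaves a temporary C3–C6 bond of a 2-oxabicyclo[3.2.0]heptane-3,6-dione.
5. That bicycle (γ-lactone, first ring, plus a temporary cyclobutanone) comes from an auxiliary-controlled intramolecular keteniminium–enol ester [2+2] that forms C3–C4 and C5–C6. Enabling feature: C4 carries the lactone oxygen, a methyl and a CH2, so it is the carbon of an acetone enol ester of C1; joining the two peroxide-bearing carbons C3 and C6 turns C1–C2–C3–C6 into a succinyl unit and C3–C4–C5–C6 into a cyclobutanone.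

Key step: step 3

Assumption: the (2R,5R)-auxiliary is taken to favour the (1R,5R)-cycloadduct; should the sense of induction be the opposite, the equally available (2S,5S)-amine is used with no other change.

## Route

Step 1
Reactants: 1 succinic anhydride; 2 (2R,5R)-2,5-dimethylpyrrolidine
Product: 3 4-[(2R,5R)-2,5-dimethylpyrrolidin-1-yl]-4-oxobutanoic acid
Conditions: Et3N, CH2Cl2, 0 °C to rt; aq. HCl wash
Reagents that add atoms: none
Why: Aminolysis of a cyclic anhydride by a secondary amine opens the ring once and stops at the amido acid; no stereocentre is created and those of the auxiliary are not involved.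

Step 2
Reactants: 3 4-[(2R,5R)-2,5-dimethylpyrrolidin-1-yl]-4-oxobutanoic acid; 4 propyne
Product: 5 prop-1-en-2-yl 4-[(2R,5R)-2,5-dimethylpyrrolidin-1-yl]-4-oxobutanoate
Conditions: propyne (excess, sealed vessel), RuCl2(PPh3)(p-cymene) (1 mol%), toluene, 80 °C
Reagents that add atoms: none
Why: Ruthenium-catalysed Markovnikov addition of a carboxylic acid to a terminal alkyne (hydro-oxycarbonylation) should give the 1-methylvinyl ester under neutral conditions that leave the tertiary amide untouched; no stereocentre is created.

Step 3
Reactants: 5 prop-1-en-2-yl 4-[(2R,5R)-2,5-dimethylpyrrolidin-1-yl]-4-oxobutanoate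
Product: 8 (1R,5R)-1-methyl-2-oxabicyclo[3.2.0]heptane-3,6-dione, via keteniminium triflate 6 (not isolated), via cyclobutaniminium triflate 7 (not isolated)
Conditions: Tf2O, 2,6-di-tert-butyl-4-methylpyridine, ClCH2CH2Cl, 0 °C then reflux (high dilution); then H2O, NaHCO3, rt
Reagents that add atoms: water, O
Why: Proposed new method: Tf2O converts the tertiary amide into an O-triflyl iminium salt that the hindered pyridine deprotonates to keteniminium ion 6, whose electrophilic central carbon C6 bonds to the terminal CH2 (C5) of the isopropenyl ester while its nucleophilic carbon C3 closes on the oxygen-bearing carbon C4 (asynchronous [2+2], the developing positive charge at C4 being stabilised by the ester oxygen and the methyl group), and hydrolysis of cyclobutaniminium 7 gives the ketone and frees the auxiliary. The closest known reaction type is the intramolecular keteniminium–olefin [2+2] cycloaddition of ω-alkenyl amides carrying a C2-symmetric 2,5-dimethylpyrrolidine, together with intermolecular ketene cycloadditions to enol ethers and enol esters; new here are the enol ester as the olefin and the ester link in the tether. The γ-lactone is closed by the C3–C4 bond through the three-atom tether C2–C1–O (five-membered ring, fused mode, as for hept-6-enamides giving bicyclo[3.2.0]heptan-6-ones), and the cyclobutane is closed by the C3–C4 and C5–C6 bonds. C3 and C4 should come out cis because the three-atom tether can only span one face of the four-membered ring, and their absolute configuration is set by the auxiliary, one methyl group of which blocks one face of the keteniminium so that the alkene approaches C3 from the open face. The step needs activation of the amide and not the ester (the amide oxygen is by far the more nucleophilic towards Tf2O), fused and not bridged regiochemistry (secured by the polarisation and 1,1-disubstitution of the enol ester) and face selectivity (secured by the C2 symmetry of the auxiliary, which makes both rotamers about the C–N bond equivalent).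

Step 4
Reactants: 8 (1R,5R)-1-methyl-2-oxabicyclo[3.2.0]heptane-3,6-dione
Product: 9 (1R,5S,6S)-6-hydroxy-1,6-dimethyl-2-oxabicyclo[3.2.0]heptan-3-one
Conditions: MeCeCl2 (from MeLi and anhydrous CeCl3), THF, −78 °C; AcOH quench at −78 °C
Reagents that add atoms: methyllithium (used as methylcerium dichloride), [Li]C
Why: Organocerium 1,2-addition: the non-basic methylcerium reagent should add to the strained cyclobutanone much faster than to the lactone without enolising the β-acyloxy ketone, from the convex face (methyl exo, hydroxyl endo); this centre becomes a carbonyl carbon again in step 5, so its configuration is immaterial.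

Step 5
Reactants: 9 (1R,5S,6S)-6-hydroxy-1,6-dimethyl-2-oxabicyclo[3.2.0]heptan-3-one
Product: 12 (5R)-5-methyl-5-(2-oxopropyl)furan-2(5H)-one, via hypoiodite 10 (not isolated), via β-iodo lactone 11 (not isolated)
Conditions: PhI(OAc)2, I2, CH2Cl2, visible light, rt; then Et3N (1.1 equiv), 0 °C, short contact; aq. Na2S2O3 wash
Reagents that add atoms: none
Why: Hypoiodite (alkoxy radical) β-fragmentation: the cyclobutyloxy radical from 10 should cleave the strained C3–C6 bond to the secondary C3 radical and not to the primary C5 radical, iodine transfer gives β-iodo lactone 11, and amine-induced dehydroiodination gives the conjugated butenolide; C3 becomes sp2 and C4 is untouched.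

Step 6
Reactants: 12 (5R)-5-methyl-5-(2-oxopropyl)furan-2(5H)-one
Product: 14 (4aR,7aR)-3-methoxy-3,4a-dimethyltetrahydro-3H-furo[3,2-c][1,2]dioxin-6(4H)-one (both C3 epimers), via hydroperoxy ketal 13 (not isolated)
Conditions: urea–hydrogen peroxide, Sc(OTf)3 (cat.), MeOH, rt; then evaporation, Et2NH (cat.), CF3CH2OH, rt
Reagents that add atoms: hydrogen peroxide (as urea–hydrogen peroxide), OO; methanol, CO
Why: Acid-catalysed peroxyketalisation of the methyl ketone followed by amine-catalysed intramolecular oxa-Michael addition of the hydroperoxide (6-exo-trig) to the butenolide has close precedent for 3-alkoxy-1,2-dioxanes and for this peroxylactone core; the tether from C4 forces the new C3–O bond onto the lactone face that carries C5, so C4 sets C3 (cis fusion), while the ketal carbon forms as a mixture that converges in step 7.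

Step 7
Reactants: 14 (4aR,7aR)-3-methoxy-3,4a-dimethyltetrahydro-3H-furo[3,2-c][1,2]dioxin-6(4H)-one; 15 allyltrimethylsilane
Product: 17 (3S,4aR,7aR)-3,4a-dimethyl-3-(prop-2-en-1-yl)tetrahydro-3H-furo[3,2-c][1,2]dioxin-6(4H)-one, via peroxycarbenium triflate 16 (not isolated)
Conditions: TMSOTf (cat.), CH2Cl2, −78 °C
Reagents that add atoms: none
Why: Hosomi–Sakurai allylation of a peroxycarbenium ion: TMSOTf ionises the ketal C–OMe bond and the allylsilane should attack ion 16 axially on the half-chair that has the ring-fusion methyl pseudoequatorial and the lactone C–O bond pseudoaxial (chair-like transition state, no syn-axial methyl), placing the allyl group cis to the lactone oxygen and trans to that methyl, which is the configuration of the target at C6.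

Step 8
Reactants: 17 (3S,4aR,7aR)-3,4a-dimethyl-3-(prop-2-en-1-yl)tetrahydro-3H-furo[3,2-c][1,2]dioxin-6(4H)-one; 18 hex-5-en-1-ol
Product: 19 (3S,4aR,7aR)-3-[(2E)-7-hydroxyhept-2-en-1-yl]-3,4a-dimethyltetrahydro-3H-furo[3,2-c][1,2]dioxin-6(4H)-one (E/Z mixture)
Conditions: second-generation Grubbs catalyst (5 mol%), excess 18, CH2Cl2, 40 °C
Reagents that add atoms: none
Why: Olefin cross-metathesis between two terminal alkenes, driven by loss of ethene and an excess of the cheap partner, tolerates dialkyl peroxides and free alcohols; the alkene geometry is immaterial because this double bond is reduced next.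

Step 9
Reactants: 19 (3S,4aR,7aR)-3-[(2E)-7-hydroxyhept-2-en-1-yl]-3,4a-dimethyltetrahydro-3H-furo[3,2-c][1,2]dioxin-6(4H)-one
Product: 20 (3S,4aR,7aR)-3-(7-hydroxyheptyl)-3,4a-dimethyltetrahydro-3H-furo[3,2-c][1,2]dioxin-6(4H)-one
Conditions: dipotassium azodicarboxylate, AcOH, pyridine, MeOH, 0 °C to rt
Reagents that add atoms: none
Why: Diimide reduction transfers H2 to the unpolarised C=C through a concerted cyclic transition state and should leave the O–O bond, which catalytic hydrogenation would cleave, and the lactone untouched.

Step 10
Reactants: 20 (3S,4aR,7aR)-3-(7-hydroxyheptyl)-3,4a-dimethyltetrahydro-3H-furo[3,2-c][1,2]dioxin-6(4H)-one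
Product: 21 7-[(3S,4aR,7aR)-3,4a-dimethyl-6-oxotetrahydro-3H-furo[3,2-c][1,2]dioxin-3-yl]heptanal
Conditions: Dess–Martin periodinane, CH2Cl2, rt
Reagents that add atoms: none
Why: Dess–Martin oxidation takes the primary alcohol to the aldehyde under neutral conditions without over-oxidation, and the peroxide and lactone are inert to the hypervalent iodine reagent.

Step 11
Reactants: 21 7-[(3S,4aR,7aR)-3,4a-dimethyl-6-oxotetrahydro-3H-furo[3,2-c][1,2]dioxin-3-yl]heptanal; 22 diethyl [(2E)-3-phenylprop-2-en-1-yl]phosphonate
Product: 23 plakortolide Q
Conditions: 22, LiHMDS (1.0 equiv to 22), THF, −78 °C; then 21 added, −78 to 0 °C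
Reagents that add atoms: none
Why: Horner–Wadsworth–Emmons olefination with the preformed allylic phosphonate anion, used without excess base at low temperature, should form the new C13=C14 bond with E geometry and keep the E styryl bond, giving the (7E,9E)-diene without touching a stereocentre.

## Compound list

1 | succinic anhydride | O=C1CCC(=O)O1 | starting material
2 | (2R,5R)-2,5-dimethylpyrrolidine | C[C@@H]1CC[C@@H](C)N1 | starting material
3 | 4-[(2R,5R)-2,5-dimethylpyrrolidin-1-yl]-4-oxobutanoic acid | C[C@@H]1CC[C@@H](C)N1C(=O)CCC(=O)O | intermediate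
4 | propyne | CC#C | starting material
5 | prop-1-en-2-yl 4-[(2R,5R)-2,5-dimethylpyrrolidin-1-yl]-4-oxobutanoate | C[C@@H]1CC[C@@H](C)N1C(=O)CCC(=O)OC(C)=C | intermediate
6 | keteniminium triflate: (2R,5R)-2,5-dimethyl-1-[4-oxo-4-(prop-1-en-2-yloxy)but-1-en-1-ylidene]pyrrolidin-1-ium trifluoromethanesulfonate | C[C@@H]1CC[C@@H](C)[N+]1=C=CCC(=O)OC(C)=C.[O-]S(=O)(=O)C(F)(F)F | intermediate
7 | cyclobutaniminium triflate: (2R,5R)-2,5-dimethyl-1-(1-methyl-3-oxo-2-oxabicyclo[3.2.0]heptan-6-ylidene)pyrrolidin-1-ium trifluoromethanesulfonate, cis-fused, ring carbons configured as in 8 | C[C@@]12CC(=[N+]3[C@H](C)CC[C@H]3C)[C@@H]1CC(=O)O2.[O-]S(=O)(=O)C(F)(F)F | intermediate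
8 | (1R,5R)-1-methyl-2-oxabicyclo[3.2.0]heptane-3,6-dione (cis-fused cyclobutanone γ-lactone) | C[C@@]12CC(=O)[C@@H]1CC(=O)O2 | intermediate
9 | (1R,5S,6S)-6-hydroxy-1,6-dimethyl-2-oxabicyclo[3.2.0]heptan-3-one (methyl exo, hydroxyl endo) | C[C@@]12C[C@](C)(O)[C@@H]1CC(=O)O2 | intermediate
10 | hypoiodite of 9 (O–I in place of O–H, configuration as in 9) | C[C@@]12C[C@](C)(OI)[C@@H]1CC(=O)O2 | intermediate
11 | (5R)-4-iodo-5-methyl-5-(2-oxopropyl)oxolan-2-one (both C4 epimers) | CC(=O)C[C@@]1(C)OC(=O)CC1I | intermediate
12 | (5R)-5-methyl-5-(2-oxopropyl)furan-2(5H)-one | CC(=O)C[C@@]1(C)OC(=O)C=C1 | intermediate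
13 | (5R)-5-(2-hydroperoxy-2-methoxypropyl)-5-methylfuran-2(5H)-one (both epimers at the ketal carbon) | COC(C)(OO)C[C@@]1(C)OC(=O)C=C1 | intermediate
14 | (4aR,7aR)-3-methoxy-3,4a-dimethyltetrahydro-3H-furo[3,2-c][1,2]dioxin-6(4H)-one (cis-fused, both C3 epimers) | COC1(C)C[C@@]2(C)OC(=O)C[C@H]2OO1 | intermediate
15 | allyltrimethylsilane | C=CC[Si](C)(C)C | starting material
16 | peroxycarbenium triflate: cation of 14 after loss of methoxide, positive charge shared by the ketal carbon and the adjacent peroxide oxygen | C[C+]1C[C@@]2(C)OC(=O)C[C@H]2OO1.[O-]S(=O)(=O)C(F)(F)F | intermediate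
17 | (3S,4aR,7aR)-3,4a-dimethyl-3-(prop-2-en-1-yl)tetrahydro-3H-furo[3,2-c][1,2]dioxin-6(4H)-one | C=CC[C@@]1(C)C[C@@]2(C)OC(=O)C[C@H]2OO1 | intermediate
18 | hex-5-en-1-ol | C=CCCCCO | starting material
19 | (3S,4aR,7aR)-3-[(2E)-7-hydroxyhept-2-en-1-yl]-3,4a-dimethyltetrahydro-3H-furo[3,2-c][1,2]dioxin-6(4H)-one (E isomer drawn, E/Z mixture) | OCCCC/C=C/C[C@@]1(C)C[C@@]2(C)OC(=O)C[C@H]2OO1 | intermediate
20 | (3S,4aR,7aR)-3-(7-hydroxyheptyl)-3,4a-dimethyltetrahydro-3H-furo[3,2-c][1,2]dioxin-6(4H)-one | OCCCCCCC[C@@]1(C)C[C@@]2(C)OC(=O)C[C@H]2OO1 | intermediate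
21 | 7-[(3S,4aR,7aR)-3,4a-dimethyl-6-oxotetrahydro-3H-furo[3,2-c][1,2]dioxin-3-yl]heptanal | O=CCCCCCC[C@@]1(C)C[C@@]2(C)OC(=O)C[C@H]2OO1 | intermediate
22 | diethyl [(2E)-3-phenylprop-2-en-1-yl]phosphonate | CCOP(=O)(OCC)C/C=C/c1ccccc1 | starting material
23 | plakortolide Q, (3S,4aR,7aR)-3,4a-dimethyl-3-[(7E,9E)-10-phenyldeca-7,9-dien-1-yl]tetrahydro-3H-furo[3,2-c][1,2]dioxin-6(4H)-one | C[C@]1(CCCCCC/C=C/C=C/c2ccccc2)C[C@@]2(C)OC(=O)C[C@H]2OO1 | target

## Step count and risks

Total step count: 11. Longest linear sequence: 11 steps (from 1 and 2 to 23).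

Steps most likely to fail:

Step 3 (proposed new method). The keteniminium carbon may be captured by the neighbouring ester carbonyl oxygen instead of the alkene, the s-trans preference of the ester may keep the alkene out of reach at practical temperatures, or the facial bias of the auxiliary may be weak on this tether. The fallback drops the chiral iminium and uses the thermal intramolecular ketene–olefin [2+2] cycloaddition of an achiral acid chloride, a known reaction type, followed by resolution. It sets out from 1: ring opening with allyl alcohol and DMAP would give monoallyl succinate F1. Ruthenium-catalysed addition of F1 to propyne as in step 2 would give allyl prop-1-en-2-yl succinate F2. Deallylation with Pd(PPh3)4 and pyrrolidine would give isopropenyl hydrogen succinate F3. Oxalyl chloride would convert F3 into acid chloride F4. Slow addition of F4 to Et3N in refluxing toluene would generate ketene F5, which should cyclise in the same regiochemical sense to the racemic cis-fused keto lactone F6. Preparative chromatography of F6 on a chiral stationary phase would deliver 8, where the fallback rejoins the route.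

Step 7. Facial control in the addition to the peroxycarbenium ion may be lost if the ion reacts through the other half-chair, and the Lewis acid may cleave the O–O bond heterolytically instead of ionising the C–OMe bond. The fallback abandons the peroxycarbenium ion and builds C6 as a tertiary alcohol that is converted to the hydroperoxide and closed by oxa-Michael addition, without stereocontrol at C6 but with separable epimers. It sets out from 12: 1,2-addition of TBSO(CH2)7MgBr/CeCl3 to the ketone would give tertiary alcohol F8. Acid-catalysed perhydrolysis (50% H2O2, cat. H2SO4), which passes through the tertiary cation and also removes the silyl group, would give tertiary hydroperoxide F9. Et2NH in CF3CH2OH would then close the dioxane onto the butenolide as in step 6, giving 20 and its C3 epimer F10. After chromatographic separation the fallback rejoins the route at 20.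

Step 5. During dehydroiodination the base may instead trigger β-elimination of the lactone carboxylate from the β-acyloxy ketone, opening the lactone and erasing C4. The C3 radical may also react before iodine transfer. The fallback avoids the keto butenolide and every base by inserting O2 directly: it sets out from 9, which under Co(acac)2 and O2 (1 atm) should undergo aerobic oxidative ring expansion. The alkoxy radical fragments as in step 5, the C3 radical traps O2, and the hydroperoxide that forms on the face cis to the acetonyl arm closes onto the new ketone to give peroxy hemiketal F7. Material trapped on the other face cannot close and is lost. Exchange of the hemiketal hydroxyl in MeOH with a catalytic amount of pyridinium p-toluenesulfonate would give 14, where the fallback rejoins the route.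

Further compounds
F1 | step 3 | 4-oxo-4-(prop-2-en-1-yloxy)butanoic acid (monoallyl succinate) | C=CCOC(=O)CCC(=O)O
F2 | step 3 | prop-2-en-1-yl prop-1-en-2-yl butanedioate | C=CCOC(=O)CCC(=O)OC(C)=C
F3 | step 3 | 4-oxo-4-(prop-1-en-2-yloxy)butanoic acid (isopropenyl hydrogen succinate) | CC(=C)OC(=O)CCC(=O)O
F4 | step 3 | prop-1-en-2-yl 4-chloro-4-oxobutanoate | CC(=C)OC(=O)CCC(=O)Cl
F5 | step 3 | prop-1-en-2-yl 4-oxobut-3-enoate (ketene, not isolated) | CC(=C)OC(=O)CC=C=O
F6 | step 3 | racemic cis-fused 1-methyl-2-oxabicyclo[3.2.0]heptane-3,6-dione | CC12CC(=O)C1CC(=O)O2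
F7 | step 5 | (4aR,7aR)-3-hydroxy-3,4a-dimethyltetrahydro-3H-furo[3,2-c][1,2]dioxin-6(4H)-one (peroxy hemiketal, both C3 epimers) | OC1(C)C[C@@]2(C)OC(=O)C[C@H]2OO1
F8 | step 7 | (5R)-5-(9-{[tert-butyl(dimethyl)silyl]oxy}-2-hydroxy-2-methylnonyl)-5-methylfuran-2(5H)-one (both carbinol epimers) | CC(O)(CCCCCCCO[Si](C)(C)C(C)(C)C)C[C@@]1(C)OC(=O)C=C1
F9 | step 7 | (5R)-5-(2-hydroperoxy-9-hydroxy-2-methylnonyl)-5-methylfuran-2(5H)-one (both epimers at the peroxide carbon) | CC(OO)(CCCCCCCO)C[C@@]1(C)OC(=O)C=C1
F10 | step 7 | (3R,4aR,7aR)-3-(7-hydroxyheptyl)-3,4a-dimethyltetrahydro-3H-furo[3,2-c][1,2]dioxin-6(4H)-one (C3 epimer of 20) | OCCCCCCC[C@]1(C)C[C@@]2(C)OC(=O)C[C@H]2OO1
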